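**Retrosynthetic overview**
1. The depside ester bond is cut into ring A as 2,4-dimethoxy-6-pentylbenzoyl chloride and ring B as benzyl 2,4-dihydroxy-6-propylbenzoate; ring B is acylated at its free 4-OH, then 2-O-methylated, and hydrogenolysis of the benzyl ester ends the route.
2. The strategy rests on ring A: C1 carboxyl, C2 methoxy and C6 pentyl sit on three adjacent carbons and the C4 methoxy lies between C3-H and C5-H. Ring A C1, C2, C5 and C6 map onto C5, C6, C3 and C4 of a 6-methoxy-2-pyranone-5-carboxylate, and ring A C3-C4 onto the two carbons of 1,1-dimethoxyethene.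
3. Ring A is therefore made from the pyranone ring by inverse-demand (4+2) cycloaddition, loss of CO2 and loss of methanol, with both methyl ethers arriving in place.
4. The pyranone comes from dimethyl malonate and methyl oct-2-ynoate by Michael addition and lactonisation with loss of methanol.
5. Ring order: the pyranone ring first, ring A from it; ring B is bought as 5-propylresorcinol and only carboxylated and benzylated.

Key step: step 3

Assumption: the target has no stereocentre, and 5-propylbenzene-1,3-diol and methyl magnesium carbonate solution in DMF are taken as purchasable.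

**Route**

Step 1
Reactants: 1 methyl oct-2-ynoate; 2 dimethyl malonate
Product: 3 trimethyl 2-pentylprop-1-ene-1,3,3-tricarboxylate (E/Z mixture, used crude)
Conditions: NaOMe (1.05 equiv), MeOH, 0 °C to reflux; cold dilute HCl quench
Reagents that add atoms: none
Why: Michael addition of sodiomalonate to the β-carbon of the ynoate; a full equivalent of base is used because the adduct, a vinylogous malonate, is more acidic than dimethyl malonate, and all E/Z and double-bond isomers share one delocalised anion.

Step 2
Reactants: 3 trimethyl 2-pentylprop-1-ene-1,3,3-tricarboxylate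
Product: 4 methyl 6-methoxy-2-oxo-4-pentyl-2H-pyran-5-carboxylate
Conditions: neat, 180–200 °C, reduced pressure with removal of MeOH; then bulb-to-bulb distillation, moisture excluded
Reagents that add atoms: none
Why: Thermal lactonisation, the classical closure of 2-(alkoxycarbonyl)glutaconates to 6-alkoxy-2-pyranone-5-carboxylates: in the Z isomer the enol oxygen of the malonate unit attacks the cis acrylate ester (6-exo-trig acyl substitution), the E isomer feeds in through the shared enol and alkylidenemalonate tautomers, and distilling off methanol drives the closure.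

Step 3
Reactants: 4 methyl 6-methoxy-2-oxo-4-pentyl-2H-pyran-5-carboxylate; 5 1,1-dimethoxyethene
Product: 8 methyl 2,4-dimethoxy-6-pentylbenzoate, via bridged lactone 6 (not isolated), via cyclohexadiene ketal 7 (not isolated)
Conditions: 5 (4 equiv), dry toluene, sealed tube, 140–160 °C
Reagents that add atoms: none
Why: In an inverse-electron-demand Diels-Alder reaction the nucleophilic CH2 of 1,1-dimethoxyethene bonds to pyranone C6, the diene terminus made electrophilic by the C5 ester and its two oxygens, and the acetal carbon bonds to C3 in an asynchronous (4+2) addition that gives bridged lactone 6; these are ring A bonds C2-C3 and C4-C5. Cycloreversion of 6 expels CO2 to give cyclohexadiene ketal 7, and thermal 1,2-elimination of methanol across ring A C3-C4 aromatises it to 8. The closest known reactions are the cycloadditions of alkyl coumalates and of 3-carbomethoxy-2-pyranones with ketene acetals that end in decarboxylative aromatisation. Ring A is closed by this intermolecular (4+2) cycloaddition, formed first as part of the 2-oxabicyclo[2.2.2]octenone and then freed by loss of the lactone bridge. No stereocentre survives, since the two bridgehead centres of 6 form as a racemate and vanish on loss of CO2. The step needs regioselectivity (CH2 to C6, not to C3, which would give the 2,3-dimethoxy isomer); the matched polarisation of the 6-alkoxy-5-ester diene and the ketene acetal should secure it, and excess acetal with strong heating should offset the deactivation by the 6-methoxy donor.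

Step 4
Reactants: 8 methyl 2,4-dimethoxy-6-pentylbenzoate
Product: 9 2,4-dimethoxy-6-pentylbenzoic acid
Conditions: KOH, DMSO/H2O (4:1), 100 °C; then cold 1 M HCl to pH 3
Reagents that add atoms: potassium hydroxide, [K+].[OH-]
Why: Saponification of a di-ortho-substituted benzoate by poorly solvated hydroxide in aqueous DMSO; the aryl methyl ethers are inert to hydroxide and cold, mild acidification should avoid protodecarboxylation of the electron-rich acid.

Step 5
Reactants: 9 2,4-dimethoxy-6-pentylbenzoic acid
Product: 10 2,4-dimethoxy-6-pentylbenzoyl chloride (crude, after evaporation)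
Conditions: (COCl)2, DMF (cat.), CH2Cl2, 0 °C to rt
Reagents that add atoms: oxalyl chloride, ClC(=O)C(=O)Cl
Why: Acid chloride formation through the Vilsmeier-type chloroiminium catalyst under cold, non-aqueous conditions, with only gaseous by-products and no reagent able to cleave the ortho methyl ether.

Step 6
Reactants: 11 5-propylbenzene-1,3-diol
Product: 12 2,4-dihydroxy-6-propylbenzoic acid
Conditions: methyl magnesium carbonate (MeOMgOCO2Me, 2 M in DMF, excess), 120–130 °C, N2; then ice-cold dilute HCl
Reagents that add atoms: methyl magnesium carbonate, COC(=O)O[Mg]OC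
Why: Kolbe-Schmitt-type ortho-carboxylation with the Stiles reagent, in which the magnesium phenoxide delivers CO2 to the ortho carbon that is para to the second hydroxyl and the product is held as its magnesium salicylate chelate, as in the carboxylation of 5-alkylresorcinols to 6-alkyl-β-resorcylic acids.

Step 7
Reactants: 12 2,4-dihydroxy-6-propylbenzoic acid
Product: 13 benzyl 2,4-dihydroxy-6-propylbenzoate
Conditions: KHCO3 (1.1 equiv), BnBr (1.05 equiv), DMF, rt
Reagents that add atoms: benzyl bromide, BrCc1ccccc1
Why: Chemoselective SN2 O-alkylation of the carboxylate, since hydrogencarbonate deprotonates only the carboxylic acid and not the phenols, and room temperature avoids decarboxylation.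

Step 8
Reactants: 10 2,4-dimethoxy-6-pentylbenzoyl chloride; 13 benzyl 2,4-dihydroxy-6-propylbenzoate
Product: 14 benzyl 4-[(2,4-dimethoxy-6-pentylbenzoyl)oxy]-2-hydroxy-6-propylbenzoate
Conditions: Et3N (1.2 equiv), DMAP (cat.), CH2Cl2, 0 °C to rt; 10 added slowly (1.0 equiv)
Reagents that add atoms: none
Why: DMAP-catalysed O-acylation with the usual depside-coupling selectivity: the 4-OH is the more acidic, non-chelated phenol, whereas the 2-OH is hydrogen-bonded to and flanked by the ester, so one acyl group should enter at O4.

Step 9
Reactants: 14 benzyl 4-[(2,4-dimethoxy-6-pentylbenzoyl)oxy]-2-hydroxy-6-propylbenzoate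
Product: 15 benzyl 4-[(2,4-dimethoxy-6-pentylbenzoyl)oxy]-2-methoxy-6-propylbenzoate
Conditions: MeI (3 equiv), K2CO3 (2 equiv), dry acetone, reflux
Reagents that add atoms: iodomethane, CI
Why: Williamson O-methylation of the one remaining, hydrogen-bonded phenol; the di-ortho-substituted depside ester and the benzyl ester should be inert to anhydrous carbonate.

Step 10
Reactants: 15 benzyl 4-[(2,4-dimethoxy-6-pentylbenzoyl)oxy]-2-methoxy-6-propylbenzoate
Product: 16 4-[(2,4-dimethoxy-6-pentylbenzoyl)oxy]-2-methoxy-6-propylbenzoic acid (target)
Conditions: H2 (1 atm), 10% Pd/C, EtOAc, rt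
Reagents that add atoms: none
Why: Hydrogenolysis of the benzyl ester over palladium on carbon under neutral conditions, which leaves the aryl ester, the aryl methyl ethers and both arenes untouched.

**Compound list**
1 | methyl oct-2-ynoate | CCCCCC#CC(=O)OC | starting material
2 | dimethyl malonate | COC(=O)CC(=O)OC | starting material
3 | trimethyl 2-pentylprop-1-ene-1,3,3-tricarboxylate (E/Z mixture) | CCCCCC(=CC(=O)OC)C(C(=O)OC)C(=O)OC | intermediate
4 | methyl 6-methoxy-2-oxo-4-pentyl-2H-pyran-5-carboxylate | CCCCCC1=CC(=O)OC(OC)=C1C(=O)OC | intermediate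
5 | 1,1-dimethoxyethene | C=C(OC)OC | starting material
6 | methyl 1,8,8-trimethoxy-3-oxo-5-pentyl-2-oxabicyclo[2.2.2]oct-5-ene-6-carboxylate (racemic bridged lactone, not isolated) | COC(=O)C1=C(CCCCC)C2C(=O)OC1(OC)CC2(OC)OC | intermediate
7 | methyl 2,4,4-trimethoxy-6-pentylcyclohexa-1,5-diene-1-carboxylate (not isolated) | COC(=O)C1=C(OC)CC(OC)(OC)C=C1CCCCC | intermediate
8 | methyl 2,4-dimethoxy-6-pentylbenzoate | CCCCCc1cc(OC)cc(OC)c1C(=O)OC | intermediate
9 | 2,4-dimethoxy-6-pentylbenzoic acid | CCCCCc1cc(OC)cc(OC)c1C(=O)O | intermediate
10 | 2,4-dimethoxy-6-pentylbenzoyl chloride | CCCCCc1cc(OC)cc(OC)c1C(=O)Cl | intermediate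
11 | 5-propylbenzene-1,3-diol | CCCc1cc(O)cc(O)c1 | starting material
12 | 2,4-dihydroxy-6-propylbenzoic acid | CCCc1cc(O)cc(O)c1C(=O)O | intermediate
13 | benzyl 2,4-dihydroxy-6-propylbenzoate | CCCc1cc(O)cc(O)c1C(=O)OCc1ccccc1 | intermediate
14 | benzyl 4-[(2,4-dimethoxy-6-pentylbenzoyl)oxy]-2-hydroxy-6-propylbenzoate | CCCCCc1cc(OC)cc(OC)c1C(=O)Oc1cc(CCC)c(C(=O)OCc2ccccc2)c(O)c1 | intermediate
15 | benzyl 4-[(2,4-dimethoxy-6-pentylbenzoyl)oxy]-2-methoxy-6-propylbenzoate | CCCCCc1cc(OC)cc(OC)c1C(=O)Oc1cc(CCC)c(C(=O)OCc2ccccc2)c(OC)c1 | intermediate
16 | 4-[(2,4-dimethoxy-6-pentylbenzoyl)oxy]-2-methoxy-6-propylbenzoic acid | CCCCCc1cc(OC)cc(OC)c1C(=O)Oc1cc(CCC)c(C(=O)O)c(OC)c1 | target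

**Step count**
Total steps: 10. Longest linear sequence: 8 steps (steps 1, 2, 3, 4, 5, 8, 9, 10, from methyl oct-2-ynoate); the ring B branch (steps 6, 7) joins at step 8.

**Steps most likely to fail**

Step 3 (key cycloaddition). The 6-methoxy donor may slow the cycloaddition so far that the ketene acetal is consumed by oligomerisation, or that it attacks the lactone carbonyl and opens the pyranone, before the (4+2) addition occurs. The fallback sets out from compound 2 and returns at compound 8. Dimethyl malonate 2 would be condensed with commercial (E)-non-3-en-2-one (NaOMe, MeOH, reflux; Michael addition then Claisen ring closure) to give methyl 2-hydroxy-4-oxo-6-pentylcyclohex-2-ene-1-carboxylate F1. Aromatisation by bromination and dehydrobromination (Br2, DMF, 0 °C then 80 °C) would give methyl 2,4-dihydroxy-6-pentylbenzoate F2, and exhaustive O-methylation (MeI, K2CO3, DMF, 50 °C) would give 8.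

Step 2 (lactonisation). E/Z equilibration may be incomplete, closure may run in the opposite sense (the acrylate-derived enol onto a malonate ester, leading to the 3-carboxylate isomer), or the triester may decompose before methanol is lost. The fallback sets out from compound 2 and returns at compound 4. Hept-1-yne would be converted (n-BuLi, then Boc2O, THF, −78 °C) to tert-butyl oct-2-ynoate F3, and the sodium salt of 2 (NaH, THF) would be added to it to give 1-tert-butyl 3,3-dimethyl 2-pentylprop-1-ene-1,3,3-tricarboxylate F4. TFA in CH2Cl2 would free 5-methoxy-4-(methoxycarbonyl)-5-oxo-3-pentylpent-2-enoic acid F5. Cyclodehydration through the mixed anhydride (Ac2O, 60–80 °C) can close only from the malonate enol oxygen onto the activated carboxyl, so it should give 4 with unambiguous regiochemistry and at much lower temperature.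

Step 6 (carboxylation of ring B). Carboxylation may stay incomplete, the position between the two hydroxyls may compete, and the β-resorcylic acid may lose CO2 again on acidic work-up. The fallback sets out from compound 11, uses compound 10, and returns at compound 16, replacing the benzyl ester by a formyl group. Vilsmeier-Haack formylation of 11 (POCl3, DMF, 0 °C to rt, then aqueous NaOAc) would give 2,4-dihydroxy-6-propylbenzaldehyde F6. Acylation of its free 4-OH with acid chloride 10 (Et3N, DMAP, CH2Cl2) would give 4-formyl-3-hydroxy-5-propylphenyl 2,4-dimethoxy-6-pentylbenzoate F7. O-methylation (MeI, K2CO3, DMF) would give 4-formyl-3-methoxy-5-propylphenyl 2,4-dimethoxy-6-pentylbenzoate F8, and Pinnick oxidation (NaClO2, NaH2PO4, 2-methylbut-2-ene, t-BuOH/H2O) would give 16 directly.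

**Further compounds**
F1 | step 3 | methyl 2-hydroxy-4-oxo-6-pentylcyclohex-2-ene-1-carboxylate | CCCCCC1CC(=O)C=C(O)C1C(=O)OC
F2 | step 3 | methyl 2,4-dihydroxy-6-pentylbenzoate | CCCCCc1cc(O)cc(O)c1C(=O)OC
F3 | step 2 | tert-butyl oct-2-ynoate | CCCCCC#CC(=O)OC(C)(C)C
F4 | step 2 | 1-tert-butyl 3,3-dimethyl 2-pentylprop-1-ene-1,3,3-tricarboxylate | CCCCCC(=CC(=O)OC(C)(C)C)C(C(=O)OC)C(=O)OC
F5 | step 2 | 5-methoxy-4-(methoxycarbonyl)-5-oxo-3-pentylpent-2-enoic acid | CCCCCC(=CC(=O)O)C(C(=O)OC)C(=O)OC
F6 | step 6 | 2,4-dihydroxy-6-propylbenzaldehyde | CCCc1cc(O)cc(O)c1C=O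
F7 | step 6 | 4-formyl-3-hydroxy-5-propylphenyl 2,4-dimethoxy-6-pentylbenzoate | CCCCCc1cc(OC)cc(OC)c1C(=O)Oc1cc(CCC)c(C=O)c(O)c1
F8 | step 6 | 4-formyl-3-methoxy-5-propylphenyl 2,4-dimethoxy-6-pentylbenzoate | CCCCCc1cc(OC)cc(OC)c1C(=O)Oc1cc(CCC)c(C=O)c(OC)c1
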